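**Retrosynthetic overview**

1. Target 34 comes from its bis-TBS ether 33 by desilylation.
2. Key step: 33 comes from the acyclic iodo-aldehyde 30. An alkenyl iodide/aldehyde coupling makes the C5–C6 bond and closes the ten-membered carbocycle, and the new C6 alkoxide closes the γ-lactone on the C12 methyl ester in the same flask.
3. 30 comes from a titanium aldol (C7–C8) of succinate imide 21 (C11 from (S)-methylsuccinic acid) with the β,γ-unsaturated aldehyde 15, then O8 acylation with acid 27 and reduction of the imide to the C6 aldehyde.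
4. 15 comes from but-3-yn-1-ol by carboalumination/oxirane opening (E C1=C10) and carbomagnesiation–iodination of propargyl alcohol (Z C4=C5 iodide).
5. Ring order: no ring exists before step 14; there the carbocycle forms first and the lactone directly after it, in one operation.

Assumption: (S)-methylsuccinic acid, (4R)-4-benzyl-1,3-thiazolidine-2-thione and 2-(hydroxymethyl)prop-2-enoic acid are purchased; atom labels C1–C15 follow germacrane numbering (C12 lactone carbonyl, C6 lactone carbinol, C8 ester carbinol).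

**Route**

Step 1
Reactants: 1 but-3-yn-1-ol
Product: 2 1-[(but-3-yn-1-yloxy)methyl]-4-methoxybenzene
Conditions: NaH, 4-methoxybenzyl chloride, Bu4NI (cat.), THF/DMF, 0 → 25 °C
Reagents that add atoms: 4-methoxybenzyl chloride, COc1ccc(CCl)cc1
Why: Williamson etherification; NaH removes only the O–H, so the alkyne C–H is untouched, and no stereocenter is involved.

Step 2
Reactants: 2 1-[(but-3-yn-1-yloxy)methyl]-4-methoxybenzene; 3 oxirane
Product: 6 (3E)-6-[(4-methoxyphenyl)methoxy]-4-methylhex-3-en-1-ol, via alkenylalane 4 (not isolated), via lithium alanate 5 (not isolated)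
Conditions: AlMe3, Cp2ZrCl2 (25 mol %), CH2Cl2, 0 → 25 °C; excess AlMe3 evaporated; n-BuLi, THF, −78 °C; then 3, −78 → 0 °C; aq. NH4Cl
Reagents that add atoms: trimethylaluminium, C[Al](C)C
Why: Negishi zirconium-catalysed carboalumination adds Me and Al syn across the terminal alkyne (Me to the internal carbon), which fixes the E C1=C10 alkene, and the alanate opens oxirane with retention of alkene geometry.

Step 3
Reactants: 6 (3E)-6-[(4-methoxyphenyl)methoxy]-4-methylhex-3-en-1-ol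
Product: 7 1-({[(3E)-6-bromo-3-methylhex-3-en-1-yl]oxy}methyl)-4-methoxybenzene
Conditions: CBr4, PPh3, CH2Cl2, 0 °C
Reagents that add atoms: carbon tetrabromide, BrC(Br)(Br)Br
Why: Appel reaction converts the primary alcohol to the bromide under neutral conditions that leave the PMB ether and the trisubstituted alkene alone.

Step 4
Reactants: 7 1-({[(3E)-6-bromo-3-methylhex-3-en-1-yl]oxy}methyl)-4-methoxybenzene; 8 prop-2-yn-1-ol
Product: 12 (2Z)-3-iodo-2-[(3E)-6-[(4-methoxyphenyl)methoxy]-4-methylhex-3-en-1-yl]prop-2-en-1-ol, via chloromagnesium propargyl alkoxide 9 (not isolated), via Grignard reagent 10 (not isolated), via alkenylmagnesium chelate 11 (not isolated)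
Conditions: 7, Mg, THF, 40 °C; separately 8, i-PrMgCl, THF, 0 °C; combine, CuI (10 mol %), 0 → 25 °C; then I2, −40 → 0 °C; aq. NH4Cl
Reagents that add atoms: iodine, II
Why: Duboudin copper-catalysed anti-carbomagnesiation of the propargylic magnesium alkoxide puts the alkyl group on C4 and Mg on C5 cis to CH2O in a five-membered chelate, so iodinolysis with retention gives only the Z iodoalkene (I cis to CH2OH) needed later at C4=C5.

Step 5
Reactants: 12 (2Z)-3-iodo-2-[(3E)-6-[(4-methoxyphenyl)methoxy]-4-methylhex-3-en-1-yl]prop-2-en-1-ol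
Product: 13 tert-butyl{[(2Z)-3-iodo-2-[(3E)-6-[(4-methoxyphenyl)methoxy]-4-methylhex-3-en-1-yl]prop-2-en-1-yl]oxy}dimethylsilane
Conditions: TBSCl, imidazole, CH2Cl2, 0 → 25 °C
Reagents that add atoms: tert-butyl(chloro)dimethylsilane, CC(C)(C)[Si](C)(C)Cl
Why: Standard silylation of the primary allylic alcohol; the TBS ether stays on to the last step.

Step 6
Reactants: 13 tert-butyl{[(2Z)-3-iodo-2-[(3E)-6-[(4-methoxyphenyl)methoxy]-4-methylhex-3-en-1-yl]prop-2-en-1-yl]oxy}dimethylsilane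
Product: 14 (3E,7Z)-7-({[tert-butyl(dimethyl)silyl]oxy}methyl)-8-iodo-3-methylocta-3,7-dien-1-ol
Conditions: DDQ, CH2Cl2/pH 7 buffer 10:1, 0 °C
Reagents that add atoms: none
Why: Oxidative PMB cleavage by DDQ (benzylic hydride abstraction, hydrolysis of the oxocarbenium ion) spares the silyl ether, the alkenyl iodide and the trisubstituted alkene.

Step 7
Reactants: 14 (3E,7Z)-7-({[tert-butyl(dimethyl)silyl]oxy}methyl)-8-iodo-3-methylocta-3,7-dien-1-ol
Product: 15 (3E,7Z)-7-({[tert-butyl(dimethyl)silyl]oxy}methyl)-8-iodo-3-methylocta-3,7-dienal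
Conditions: Dess–Martin periodinane, NaHCO3, CH2Cl2, 0 °C; used at once
Reagents that add atoms: none
Why: Dess–Martin oxidation under buffered, non-basic conditions gives the β,γ-unsaturated aldehyde without migration of the C1=C10 alkene into conjugation.

Step 8
Reactants: 16 (2S)-2-methylbutanedioic acid
Product: 17 (3S)-3-methyloxolane-2,5-dione
Conditions: acetyl chloride, reflux; evaporate
Reagents that add atoms: none
Why: Cyclodehydration of the 1,4-diacid to the five-membered anhydride; C11 keeps its configuration under these conditions.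

Step 9
Reactants: 17 (3S)-3-methyloxolane-2,5-dione; 18 (4R)-4-benzyl-1,3-thiazolidine-2-thione
Product: 21 methyl (2S)-4-[(4R)-4-benzyl-2-sulfanylidene-1,3-thiazolidin-3-yl]-2-methyl-4-oxobutanoate, via sodium thiazolidinethionide 19 (not isolated), via sodium carboxylate 20 (not isolated)
Conditions: 18, NaH, THF, 0 °C; 17, −78 → 0 °C; then MeI, DMF, 25 °C
Reagents that add atoms: iodomethane, CI
Why: Regioselective anhydride opening, in which the bulky amide anion N-acylates at the less hindered CH2-flanked carbonyl (C6), followed by SN2 O-methylation of the carboxylate; C11 is not touched.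

Step 10
Reactants: 21 methyl (2S)-4-[(4R)-4-benzyl-2-sulfanylidene-1,3-thiazolidin-3-yl]-2-methyl-4-oxobutanoate; 15 (3E,7Z)-7-({[tert-butyl(dimethyl)silyl]oxy}methyl)-8-iodo-3-methylocta-3,7-dienal
Product: 24 methyl (2S,3R,4S,6E,10Z)-3-{[(4R)-4-benzyl-2-sulfanylidene-1,3-thiazolidin-3-yl]carbonyl}-10-({[tert-butyl(dimethyl)silyl]oxy}methyl)-4-hydroxy-11-iodo-2,6-dimethylundeca-6,10-dienoate, via chlorotitanium enolate 22 (not isolated), via titanium aldolate 23 (not isolated)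
Conditions: 21, TiCl4, i-Pr2NEt, N-methylpyrrolidin-2-one, CH2Cl2, 0 → −78 °C; then 15, −78 °C; aq. NH4Cl at −78 °C; cold work-up, crude used at once
Reagents that add atoms: none
Why: Crimmins titanium aldol (Evans syn): the Z enolate reacts through a Zimmerman–Traxler chair on the face away from the benzyl group of the (R)-auxiliary, setting C7 (R) and C8 (S) syn, while C11 is a spectator.

Step 11
Reactants: 25 2-(hydroxymethyl)prop-2-enoic acid
Product: 27 2-({[tert-butyl(dimethyl)silyl]oxy}methyl)prop-2-enoic acid, via bis-silyl compound 26 (not isolated)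
Conditions: TBSCl (2.2 equiv), imidazole, DMF, 25 °C; then K2CO3 (cat.), MeOH/H2O, 0 °C; pH 4 work-up
Reagents that add atoms: tert-butyl(chloro)dimethylsilane, CC(C)(C)[Si](C)(C)Cl
Why: Silylation of both OH and CO2H, then selective hydrolysis of the labile silyl ester, leaves the silyl ether acid.

Step 12
Reactants: 24 methyl (2S,3R,4S,6E,10Z)-3-{[(4R)-4-benzyl-2-sulfanylidene-1,3-thiazolidin-3-yl]carbonyl}-10-({[tert-butyl(dimethyl)silyl]oxy}methyl)-4-hydroxy-11-iodo-2,6-dimethylundeca-6,10-dienoate; 27 2-({[tert-butyl(dimethyl)silyl]oxy}methyl)prop-2-enoic acid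
Product: 29 methyl (2S,3R,4S,6E,10Z)-3-{[(4R)-4-benzyl-2-sulfanylidene-1,3-thiazolidin-3-yl]carbonyl}-10-({[tert-butyl(dimethyl)silyl]oxy}methyl)-4-{[2-({[tert-butyl(dimethyl)silyl]oxy}methyl)prop-2-enoyl]oxy}-11-iodo-2,6-dimethylundeca-6,10-dienoate, via acid chloride 28 (not isolated)
Conditions: 27, 1-chloro-N,N,2-trimethylprop-1-en-1-amine, CH2Cl2, 0 °C; then crude 24, pyridine, DMAP (cat.), −20 → 0 °C
Reagents that add atoms: none
Why: Acyl chloride esterification (neutral activation with the Ghosez reagent) of the C8 hydroxyl at low temperature is expected to outrun γ-lactonisation onto the C12 methyl ester, and C8 keeps its configuration.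

Step 13
Reactants: 29 methyl (2S,3R,4S,6E,10Z)-3-{[(4R)-4-benzyl-2-sulfanylidene-1,3-thiazolidin-3-yl]carbonyl}-10-({[tert-butyl(dimethyl)silyl]oxy}methyl)-4-{[2-({[tert-butyl(dimethyl)silyl]oxy}methyl)prop-2-enoyl]oxy}-11-iodo-2,6-dimethylundeca-6,10-dienoate
Product: 30 methyl (2S,3R,4S,6E,10Z)-10-({[tert-butyl(dimethyl)silyl]oxy}methyl)-4-{[2-({[tert-butyl(dimethyl)silyl]oxy}methyl)prop-2-enoyl]oxy}-3-formyl-11-iodo-2,6-dimethylundeca-6,10-dienoate
Conditions: i-Bu2AlH (1.1 equiv, added until the yellow colour fades), CH2Cl2, −78 °C; aq. potassium sodium tartrate; crude used at once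
Reagents that add atoms: none
Why: Reduction of the N-acyl thiazolidinethione by i-Bu2AlH stops at the aldehyde through a stable hemiaminal aluminate, and the activated imide reacts faster than the two esters at −78 °C; no stereocenter changes.

Step 14
Reactants: 30 methyl (2S,3R,4S,6E,10Z)-10-({[tert-butyl(dimethyl)silyl]oxy}methyl)-4-{[2-({[tert-butyl(dimethyl)silyl]oxy}methyl)prop-2-enoyl]oxy}-3-formyl-11-iodo-2,6-dimethylundeca-6,10-dienoate
Product: 33 (3S,3aR,4S,6E,10Z,11aR)-10-({[tert-butyl(dimethyl)silyl]oxy}methyl)-3,6-dimethyl-2-oxo-2,3,3a,4,5,8,9,11a-octahydrocyclodeca[b]furan-4-yl 2-({[tert-butyl(dimethyl)silyl]oxy}methyl)prop-2-enoate, via alkenylchromium species 31 (not isolated), via chromium alkoxide 32 (not isolated)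
Conditions: CrCl2 (10 equiv), NiCl2 (2 mol %), degassed DMSO/THF 3:1, 2 mM, syringe pump, 25 °C, 48 h; aq. NH4Cl
Reagents that add atoms: none
Why: Intramolecular Nozaki–Hiyama–Kishi alkenylation then lactonisation: zerovalent nickel inserts into the C5–I bond with retention, transmetalation gives alkenylchromium 31, which adds to the C6 aldehyde through a chair-chair-like ten-membered transition state with the aldehyde oxygen, the C11 branch and the O8 ester all pseudo-equatorial (H6 anti to H7, 6R), and the trivalent chromium alkoxide 32 then acylates on the C12 methyl ester to give the trans γ-lactone.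

Step 15
Reactants: 33 (3S,3aR,4S,6E,10Z,11aR)-10-({[tert-butyl(dimethyl)silyl]oxy}methyl)-3,6-dimethyl-2-oxo-2,3,3a,4,5,8,9,11a-octahydrocyclodeca[b]furan-4-yl 2-({[tert-butyl(dimethyl)silyl]oxy}methyl)prop-2-enoate
Product: 34 (3S,3aR,4S,6E,10Z,11aR)-10-(hydroxymethyl)-3,6-dimethyl-2-oxo-2,3,3a,4,5,8,9,11a-octahydrocyclodeca[b]furan-4-yl 2-(hydroxymethyl)prop-2-enoate
Conditions: HF·pyridine, pyridine, THF, 0 → 25 °C
Reagents that add atoms: none
Why: Fluoride-mediated desilylation under pyridine-buffered conditions removes both primary TBS ethers without opening the lactone, adding to the acrylate or triggering acid-induced transannular cyclisation of the 1(10),4-diene.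

**Compound list**

1 | but-3-yn-1-ol | C#CCCO | starting material
2 | 1-[(but-3-yn-1-yloxy)methyl]-4-methoxybenzene | C#CCCOCc1ccc(OC)cc1 | intermediate
3 | oxirane | C1CO1 | starting material
4 | [(1E)-4-[(4-methoxyphenyl)methoxy]-2-methylbut-1-en-1-yl]dimethylaluminium (alkenylalane) | C[Al](C)/C=C(\C)CCOCc1ccc(OC)cc1 | intermediate (not isolated)
5 | lithium butyl[(1E)-4-[(4-methoxyphenyl)methoxy]-2-methylbut-1-en-1-yl]dimethylaluminate | [Li+].CCCC[Al-](C)(C)/C=C(\C)CCOCc1ccc(OC)cc1 | intermediate (not isolated)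
6 | (3E)-6-[(4-methoxyphenyl)methoxy]-4-methylhex-3-en-1-ol | OCC/C=C(\C)CCOCc1ccc(OC)cc1 | intermediate
7 | 1-({[(3E)-6-bromo-3-methylhex-3-en-1-yl]oxy}methyl)-4-methoxybenzene | BrCC/C=C(\C)CCOCc1ccc(OC)cc1 | intermediate
8 | prop-2-yn-1-ol | C#CCO | starting material
9 | chloromagnesium prop-2-yn-1-olate | C#CCO[Mg]Cl | intermediate (not isolated)
10 | bromo[(3E)-6-[(4-methoxyphenyl)methoxy]-4-methylhex-3-en-1-yl]magnesium | Br[Mg]CC/C=C(\C)CCOCc1ccc(OC)cc1 | intermediate (not isolated)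
11 | 4-[(3E)-6-[(4-methoxyphenyl)methoxy]-4-methylhex-3-en-1-yl]-2,5-dihydro-1,2-oxamagnesole (alkenylmagnesium alkoxide chelate) | COc1ccc(COCC/C(C)=C/CCC2=C[Mg]OC2)cc1 | intermediate (not isolated)
12 | (2Z)-3-iodo-2-[(3E)-6-[(4-methoxyphenyl)methoxy]-4-methylhex-3-en-1-yl]prop-2-en-1-ol | OC/C(CC/C=C(\C)CCOCc1ccc(OC)cc1)=C\I | intermediate
13 | tert-butyl{[(2Z)-3-iodo-2-[(3E)-6-[(4-methoxyphenyl)methoxy]-4-methylhex-3-en-1-yl]prop-2-en-1-yl]oxy}dimethylsilane | CC(C)(C)[Si](C)(C)OC/C(CC/C=C(\C)CCOCc1ccc(OC)cc1)=C\I | intermediate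
14 | (3E,7Z)-7-({[tert-butyl(dimethyl)silyl]oxy}methyl)-8-iodo-3-methylocta-3,7-dien-1-ol | OCC/C(C)=C/CC/C(CO[Si](C)(C)C(C)(C)C)=C/I | intermediate
15 | (3E,7Z)-7-({[tert-butyl(dimethyl)silyl]oxy}methyl)-8-iodo-3-methylocta-3,7-dienal | O=CC/C(C)=C/CC/C(CO[Si](C)(C)C(C)(C)C)=C/I | intermediate
16 | (2S)-2-methylbutanedioic acid | OC(=O)C[C@H](C)C(=O)O | starting material
17 | (3S)-3-methyloxolane-2,5-dione | C[C@H]1CC(=O)OC1=O | intermediate
18 | (4R)-4-benzyl-1,3-thiazolidine-2-thione | S=C1N[C@H](Cc2ccccc2)CS1 | starting material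
19 | sodium (4R)-4-benzyl-2-sulfanylidene-1,3-thiazolidin-3-ide | [Na+].S=C1[N-][C@H](Cc2ccccc2)CS1 | intermediate (not isolated)
20 | sodium (2S)-4-[(4R)-4-benzyl-2-sulfanylidene-1,3-thiazolidin-3-yl]-2-methyl-4-oxobutanoate | [Na+].[O-]C(=O)[C@@H](C)CC(=O)N1[C@H](Cc2ccccc2)CSC1=S | intermediate (not isolated)
21 | methyl (2S)-4-[(4R)-4-benzyl-2-sulfanylidene-1,3-thiazolidin-3-yl]-2-methyl-4-oxobutanoate | COC(=O)[C@@H](C)CC(=O)N1[C@H](Cc2ccccc2)CSC1=S | intermediate
22 | trichloro{[(1Z,3S)-1-[(4R)-4-benzyl-2-sulfanylidene-1,3-thiazolidin-3-yl]-4-methoxy-3-methyl-4-oxobut-1-en-1-yl]oxy}titanium (Z enolate of 21) | COC(=O)[C@@H](C)/C=C(\O[Ti](Cl)(Cl)Cl)N1[C@H](Cc2ccccc2)CSC1=S | intermediate (not isolated)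
23 | trichlorotitanium alkoxide of 24 (O8–TiCl3) | COC(=O)[C@@H](C)[C@@H](C(=O)N1[C@H](Cc2ccccc2)CSC1=S)[C@@H](O[Ti](Cl)(Cl)Cl)C/C(C)=C/CC/C(CO[Si](C)(C)C(C)(C)C)=C/I | intermediate (not isolated)
24 | methyl (2S,3R,4S,6E,10Z)-3-{[(4R)-4-benzyl-2-sulfanylidene-1,3-thiazolidin-3-yl]carbonyl}-10-({[tert-butyl(dimethyl)silyl]oxy}methyl)-4-hydroxy-11-iodo-2,6-dimethylundeca-6,10-dienoate | COC(=O)[C@@H](C)[C@@H](C(=O)N1[C@H](Cc2ccccc2)CSC1=S)[C@@H](O)C/C(C)=C/CC/C(CO[Si](C)(C)C(C)(C)C)=C/I | intermediate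
25 | 2-(hydroxymethyl)prop-2-enoic acid | C=C(CO)C(=O)O | starting material
26 | tert-butyl(dimethyl)silyl 2-({[tert-butyl(dimethyl)silyl]oxy}methyl)prop-2-enoate | C=C(CO[Si](C)(C)C(C)(C)C)C(=O)O[Si](C)(C)C(C)(C)C | intermediate (not isolated)
27 | 2-({[tert-butyl(dimethyl)silyl]oxy}methyl)prop-2-enoic acid | C=C(CO[Si](C)(C)C(C)(C)C)C(=O)O | intermediate
28 | 2-({[tert-butyl(dimethyl)silyl]oxy}methyl)prop-2-enoyl chloride | C=C(CO[Si](C)(C)C(C)(C)C)C(=O)Cl | intermediate (not isolated)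
29 | methyl (2S,3R,4S,6E,10Z)-3-{[(4R)-4-benzyl-2-sulfanylidene-1,3-thiazolidin-3-yl]carbonyl}-10-({[tert-butyl(dimethyl)silyl]oxy}methyl)-4-{[2-({[tert-butyl(dimethyl)silyl]oxy}methyl)prop-2-enoyl]oxy}-11-iodo-2,6-dimethylundeca-6,10-dienoate | COC(=O)[C@@H](C)[C@@H](C(=O)N1[C@H](Cc2ccccc2)CSC1=S)[C@@H](OC(=O)C(=C)CO[Si](C)(C)C(C)(C)C)C/C(C)=C/CC/C(CO[Si](C)(C)C(C)(C)C)=C/I | intermediate
30 | methyl (2S,3R,4S,6E,10Z)-10-({[tert-butyl(dimethyl)silyl]oxy}methyl)-4-{[2-({[tert-butyl(dimethyl)silyl]oxy}methyl)prop-2-enoyl]oxy}-3-formyl-11-iodo-2,6-dimethylundeca-6,10-dienoate | COC(=O)[C@@H](C)[C@@H](C=O)[C@@H](OC(=O)C(=C)CO[Si](C)(C)C(C)(C)C)C/C(C)=C/CC/C(CO[Si](C)(C)C(C)(C)C)=C/I | intermediate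
31 | alkenylchromium dichloride derived from 30 (CrCl2 in place of I at C5) | COC(=O)[C@@H](C)[C@@H](C=O)[C@@H](OC(=O)C(=C)CO[Si](C)(C)C(C)(C)C)C/C(C)=C/CC/C(CO[Si](C)(C)C(C)(C)C)=C/[Cr](Cl)Cl | intermediate (not isolated)
32 | methyl (2S)-2-[(1R,2S,4E,8Z,10R)-8-({[tert-butyl(dimethyl)silyl]oxy}methyl)-2-{[2-({[tert-butyl(dimethyl)silyl]oxy}methyl)prop-2-enoyl]oxy}-10-[(dichlorochromio)oxy]-4-methylcyclodeca-4,8-dien-1-yl]propanoate (macrocyclic chromium alkoxide) | C=C(CO[Si](C)(C)C(C)(C)C)C(=O)O[C@H]1C/C(C)=C/CC/C(CO[Si](C)(C)C(C)(C)C)=C/[C@@H](O[Cr](Cl)Cl)[C@@H]1[C@H](C)C(=O)OC | intermediate (not isolated)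
33 | (3S,3aR,4S,6E,10Z,11aR)-10-({[tert-butyl(dimethyl)silyl]oxy}methyl)-3,6-dimethyl-2-oxo-2,3,3a,4,5,8,9,11a-octahydrocyclodeca[b]furan-4-yl 2-({[tert-butyl(dimethyl)silyl]oxy}methyl)prop-2-enoate | C=C(CO[Si](C)(C)C(C)(C)C)C(=O)O[C@H]1C/C(C)=C/CC/C(CO[Si](C)(C)C(C)(C)C)=C/[C@H]2OC(=O)[C@@H](C)[C@H]12 | intermediate
34 | (3S,3aR,4S,6E,10Z,11aR)-10-(hydroxymethyl)-3,6-dimethyl-2-oxo-2,3,3a,4,5,8,9,11a-octahydrocyclodeca[b]furan-4-yl 2-(hydroxymethyl)prop-2-enoate | C=C(CO)C(=O)O[C@H]1C/C(C)=C/CC/C(CO)=C/[C@H]2OC(=O)[C@@H](C)[C@H]12 | target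

**Step count and risks**

Total steps: 15. Longest linear sequence: 12 (steps 1–7, 10, 12, 13, 14, 15); steps 8–9 and step 11 are side branches.

Three steps most likely to fail:

1. Step 14 (ring closure with lactonisation). It may give oligomers, loss of the O8 ester from 30 by β-elimination, acyl migration from O8 to O6, or the C6 epimer; the two α-branches on C7 are similar in size, so the facial preference rests on the ring-forming transition state. Fallback: set out from 29. Exchange the thiazolidinethione for a thioester with pyridine-2-thiol and catalytic DMAP in CH2Cl2 to give the S-pyridin-2-yl thioester F1. Close the ten-membered ring as a ketone by coupling the alkenyl iodide with the thioester (NiBr2(4,4'-di-tert-butyl-2,2'-bipyridine) as precatalyst, Cp2ZrCl2, Zn, 1,3-dimethylimidazolidin-2-one/THF, 2 mM) to give the macrocyclic dienone F2. Reduce F2 with NaBH4/CeCl3 in MeOH at −78 °C, with hydride expected from the outer face of the ring; the C6 alkoxide then lactonises and the sequence comes back to the route at 33.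

2. Step 10 (aldol, with step 12 directly behind it). The free γ-hydroxy ester 24 may close onto the C12 methyl ester to the unwanted 8,12-lactone before O8 can be acylated. Fallback: set out from 17 and 18. Work up the anhydride opening with dilute HCl instead of adding MeI and isolate the carboxylic acid F3. Convert it with tert-butyl 2,2,2-trichloroacetimidate (BF3·OEt2 cat.) to the tert-butyl ester F4. Run the same titanium aldol with 15 to the tert-butyl ester aldol adduct F5, which does not lactonise under these conditions. Acylate with 28 to the acylated tert-butyl ester F6. Cleave the tert-butyl ester with TMSOTf/2,6-lutidine to the acylated carboxylic acid F7 and methylate with trimethylsilyldiazomethane, which comes back to the route at 29.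

3. Step 13 (imide to aldehyde). i-Bu2AlH may also attack the acrylate or the methyl ester, and the β-acyloxy aldehyde may eliminate during the aluminium work-up. Fallback: set out from 29. Aminolysis with N,O-dimethylhydroxylamine hydrochloride and imidazole in CH2Cl2 gives the Weinreb amide F8. Cp2Zr(H)Cl in THF at 0 → 25 °C reduces this amide to the aldehyde by hydrozirconation of the amide carbonyl, leaves the esters alone and needs only a neutral work-up; this comes back to the route at 30.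

**Further compounds**

F1 | step 14 | methyl (2S,3R,4S,6E,10Z)-10-({[tert-butyl(dimethyl)silyl]oxy}methyl)-4-{[2-({[tert-butyl(dimethyl)silyl]oxy}methyl)prop-2-enoyl]oxy}-11-iodo-2,6-dimethyl-3-[(pyridin-2-ylsulfanyl)carbonyl]undeca-6,10-dienoate | COC(=O)[C@@H](C)[C@@H](C(=O)Sc1ccccn1)[C@@H](OC(=O)C(=C)CO[Si](C)(C)C(C)(C)C)C/C(C)=C/CC/C(CO[Si](C)(C)C(C)(C)C)=C/I
F2 | step 14 | methyl (2S)-2-[(1R,2S,4E,8Z)-8-({[tert-butyl(dimethyl)silyl]oxy}methyl)-2-{[2-({[tert-butyl(dimethyl)silyl]oxy}methyl)prop-2-enoyl]oxy}-4-methyl-10-oxocyclodeca-4,8-dien-1-yl]propanoate | COC(=O)[C@@H](C)[C@H]1C(=O)/C=C(CO[Si](C)(C)C(C)(C)C)/CC/C=C(C)/C[C@@H]1OC(=O)C(=C)CO[Si](C)(C)C(C)(C)C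
F3 | step 10 | (2S)-4-[(4R)-4-benzyl-2-sulfanylidene-1,3-thiazolidin-3-yl]-2-methyl-4-oxobutanoic acid | OC(=O)[C@@H](C)CC(=O)N1[C@H](Cc2ccccc2)CSC1=S
F4 | step 10 | tert-butyl (2S)-4-[(4R)-4-benzyl-2-sulfanylidene-1,3-thiazolidin-3-yl]-2-methyl-4-oxobutanoate | CC(C)(C)OC(=O)[C@@H](C)CC(=O)N1[C@H](Cc2ccccc2)CSC1=S
F5 | step 10 | tert-butyl (2S,3R,4S,6E,10Z)-3-{[(4R)-4-benzyl-2-sulfanylidene-1,3-thiazolidin-3-yl]carbonyl}-10-({[tert-butyl(dimethyl)silyl]oxy}methyl)-4-hydroxy-11-iodo-2,6-dimethylundeca-6,10-dienoate | CC(C)(C)OC(=O)[C@@H](C)[C@@H](C(=O)N1[C@H](Cc2ccccc2)CSC1=S)[C@@H](O)C/C(C)=C/CC/C(CO[Si](C)(C)C(C)(C)C)=C/I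
F6 | step 10 | tert-butyl (2S,3R,4S,6E,10Z)-3-{[(4R)-4-benzyl-2-sulfanylidene-1,3-thiazolidin-3-yl]carbonyl}-10-({[tert-butyl(dimethyl)silyl]oxy}methyl)-4-{[2-({[tert-butyl(dimethyl)silyl]oxy}methyl)prop-2-enoyl]oxy}-11-iodo-2,6-dimethylundeca-6,10-dienoate | CC(C)(C)OC(=O)[C@@H](C)[C@@H](C(=O)N1[C@H](Cc2ccccc2)CSC1=S)[C@@H](OC(=O)C(=C)CO[Si](C)(C)C(C)(C)C)C/C(C)=C/CC/C(CO[Si](C)(C)C(C)(C)C)=C/I
F7 | step 10 | (2S,3R,4S,6E,10Z)-3-{[(4R)-4-benzyl-2-sulfanylidene-1,3-thiazolidin-3-yl]carbonyl}-10-({[tert-butyl(dimethyl)silyl]oxy}methyl)-4-{[2-({[tert-butyl(dimethyl)silyl]oxy}methyl)prop-2-enoyl]oxy}-11-iodo-2,6-dimethylundeca-6,10-dienoic acid | OC(=O)[C@@H](C)[C@@H](C(=O)N1[C@H](Cc2ccccc2)CSC1=S)[C@@H](OC(=O)C(=C)CO[Si](C)(C)C(C)(C)C)C/C(C)=C/CC/C(CO[Si](C)(C)C(C)(C)C)=C/I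
F8 | step 13 | methyl (2S,3R,4S,6E,10Z)-10-({[tert-butyl(dimethyl)silyl]oxy}methyl)-4-{[2-({[tert-butyl(dimethyl)silyl]oxy}methyl)prop-2-enoyl]oxy}-11-iodo-3-[methoxy(methyl)carbamoyl]-2,6-dimethylundeca-6,10-dienoate | COC(=O)[C@@H](C)[C@@H](C(=O)N(C)OC)[C@@H](OC(=O)C(=C)CO[Si](C)(C)C(C)(C)C)C/C(C)=C/CC/C(CO[Si](C)(C)C(C)(C)C)=C/I
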